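(Readings and results are calculated on assumed constants, and the scatter is random.)

Find the share of J turned to Z in amber at the asked time, the opening exponent in G, and what the teal and green readings show.

| setting | teal | green | amber |
|---|---|---|---|
| J | 1.00 M | 1.00 M | 0.330 M |
| Q | 1.50 M | 1.50 M | 4.50 M |
| G | 0.100 M | 0.300 M | 0.100 M |
| time |  |  | 5.5 min |

| run | time / min | [Z] / M |
|---|---|---|
| teal run | 0.31 | 0.010 |
| teal run | 0.95 | 0.062 |
| teal run | 1.8 | 0.167 |
| teal run | 2.9 | 0.259 |
| teal run | 4.1 | 0.348 |
| teal run | 5.5 | 0.444 |
| green run | 0.31 | 0.027 |
| green run | 0.95 | 0.132 |
| green run | 1.8 | 0.291 |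
| green run | 2.9 | 0.430 |
| green run | 4.1 | 0.540 |
| green run | 5.5 | 0.637 |

(scatter of a reading: 0.005 M)

1. how the opening rate goes with [G] round the charge of the teal run: the exponent of the rate at two percent of J gone to Z
2. Z in the amber run at 5.5 min, as a share of the J charged
3. which of these the readings show (the catalyst wakes slowly / the product ties up the catalyst / the product speeds the reaction)

- Overall: J + Q -> Z, with G as catalyst.
- Constant volume, constant temperature.
- "The second partner" is Q.
- An order is taken over about fifteen percent of the charge, up and down.

1. Start from the bench rule for a reagent in excess: call the flask pseudo-first-order, hold Q at its mean, and take the share turned as one minus the exponential of constant × Q × time. Amber suits it, with Q at 13.6 times J, against 1.50 in teal.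

2. Take the constant from teal, whose G charge equals amber's. Q is not in excess in teal, so use the integrated form for J and Q between the readings at 2.9 min and 5.5 min. It reads 0.0968 L mol⁻¹ min⁻¹. Call this the awake constant: the rate per unit of J and of Q after the climb. Assume first order in Q.

3. Find the border. Run from zero time, the constant puts teal Z at 0.0450 M at the first reading, but the reading is 0.010 M, which is less, a ratio of 0.222. So the rule fails at the opening, and I read a catalyst that wakes slowly. Extending the late line back gives a teal lag of 0.622 min. Green, read the same way, gives a constant of 0.182 L mol⁻¹ min⁻¹ and a lag of 0.431 min.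

4. Reckon amber. The full clock gives 90.0 %; the clock less the teal lag gives 87.1 %. Commit to the second.

5. The forecast gives 86 %, a little below my figure, with an exponent of 0.35, and says “There is no sign of later product inhibition or continued acceleration, so the catalyst wakes slowly”.

6. The flask gives 87.9 %, and the catalyst wakes slowly.

    2 Gu ⇌ G2, settled at all times (9.770 L mol⁻¹)
    Gu + J + Q → Z + Gu (1.824 L² mol⁻² min⁻¹)
    G + Q → Gu + Q (1.044 L mol⁻¹ min⁻¹)

The opening exponent is 0.48, against the forecast's 0.35. The teal rate where two percent of the J has turned is 0.079 M min⁻¹, which is 0.542 of the awake constant times the teal charges of J and Q. In the green run, the green constant and lag put half of the J charged turned at 3.60 min; the flask has 3.61 min.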